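Abbreviations: TBS = tert‑butyldimethylsilyl, TIPS = triisopropylsilyl.

## The problem

Target 23 is a dibenzylbutyrolactone lignan with one benzylic position oxidised. Its only ring is a γ‑lactone (O1, C2 carbonyl, C3, C4, C5). C3 carries an (S)‑hydroxy(4‑hydroxy‑3‑methoxyphenyl)methyl group and C4 a 4‑hydroxy‑3‑methoxybenzyl group, so the task is acyclic stereocontrol folded onto a five‑membered ring, not ring construction. Three contiguous stereocentres have to be set: the carbinol carbon (S), C3 (S) and C4 (R), with the two ring substituents trans. The carbinol and C3 stand in a syn β‑hydroxy carbonyl relationship and can be made together in a reagent‑controlled aldol reaction. C3 can in turn direct C4 through the ring, because a 3,4‑trans butanolide is more stable than its cis isomer; C4 itself is not α to a carbonyl and cannot be corrected by enolisation once the skeleton is complete. The functionality is fragile: base cleaves the β‑hydroxy lactone by retro‑aldol reaction and epimerises C3, acid ionises the para‑hydroxybenzylic carbinol (epimerisation, dehydration, Friedel–Crafts closure onto the second arene), hydrogenolysis threatens the same C–O bond, and the free guaiacol rings are easily oxidised. The feature that opens a short route is that C4 bears two one‑carbon arms, the ring carbon C5 and the benzylic CH2. If both begin as CH2OH, C4 is prochiral, lactonisation onto either arm creates the stereocentre, and the free arm of the product can attack the lactone carbonyl, so the two lactones can interconvert and the choice between the arms can be left to the thermodynamic preference dictated by C3.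

## Retrosynthesis

**23 ⇒ 22.** Only O–Si bonds are cut. All three hydroxyl groups are carried as silyl ethers (TBS on the carbinol, TIPS on both phenols) because buffered fluoride is the one deprotection that needs neither acid, base nor hydrogen, each of which 23 tolerates poorly. Compound 22 is no simpler in skeleton, but it is robust. The forward step must stay close to neutral.

**22 ⇒ 19 + 21.** The bond between the benzylic CH2 on C4 and its arene is cut, giving iodomethyl lactone 19 and aryl bromide 21. Cutting C4–CH2 instead would call for a conjugate addition that sets C4 kinetically, and cutting at C3 on the finished lactone would ask a lactone enolate to choose the face of an aldehyde. The chosen cut removes a whole aryl unit, touches no stereocentre and reduces the benzyl group to a one‑carbon arm on C4. The forward reaction must join a primary alkyl electrophile to an electron‑rich aryl halide without a base that could enolise C3; a nickel‑catalysed reductive coupling of the two halides fits. Bromide 21 is one silylation away from commercial 20.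

**19 ⇒ 18.** Exchange of iodine for hydroxyl leads to hydroxymethyl lactone 18. This is a functional‑group change only, but it shows that C4 now carries CH2OH and the ring CH2O, two arms of the same oxidation level. The forward step is a substitution at an unhindered primary carbon.

**18 ⇒ 15.** Cutting the acyl C2–O1 bond unfolds the ring to a carboxylic acid whose C4 bears two hydroxymethyl groups; tied as an acetonide they give acid 15, in which C4 is not a stereocentre. One ring and one stereocentre disappear, and what remains is a syn aldol with a symmetric α‑substituent. A kinetic choice between the diastereotopic arms would be hard to predict. Instead, diol acid 16 set free from 15 closes to both lactones, cis 17 and trans 18, which exchange through the free arm, and the equilibrium should favour 18. The carbinol stays as its TBS ether: the bulk enlarges the trans preference and the ether suppresses benzylic ionisation under the acid used.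

**15 ⇒ 13 ⇒ 12.** Acid 15 is the hydrolysis product of N‑acyl oxazolidinone 13, the silyl ether of aldol adduct 12. Silylation comes before auxiliary removal so that the electron‑rich benzylic aldol is never exposed to base with a free hydroxyl. Because the hydrolysis is alkaline, the phenol is carried as a TIPS ether, which is less base‑labile than a TBS ether.

**12 ⇒ 7 + 9.** The bond between the future C3 and the carbinol carbon is an aldol bond. Cutting it gives imide 7 and silylated vanillin 9 (one step from vanillin 8). A boron‑mediated aldol of the imide sets both centres through a closed transition state with predictable absolute sense: the (S)‑auxiliary 5 delivers the (2S,3S) syn adduct. Precursor 7 has no stereocentre outside the auxiliary.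

**7 ⇒ 4 + 5; 4 ⇒ 3 ⇒ 2 ⇒ 1.** Imide 7 is the N‑acyl derivative of 5 with the symmetric acid 4. In 4 the CH2CO2H unit is the cleavage product of an allyl group and the dioxane is the acetonide of a 1,3‑diol, so 4 goes back through alkene 3 and diol 2 to diethyl allylmalonate 1. The two ester carbons of 1 become the two arms on C4.

## Roads not taken

**Alternative 1:** The cut runs through the C3–C4 bond and both benzylic C–O bonds and leads to two molecules of (E)‑ferulic acid A1. Forward, FeCl3 and air oxidise A1 to phenoxyl radicals that couple at their β‑carbons; each carboxylate then adds to the quinone methide of the other half and the cis‑fused dilactone A2 results.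
- Merits: the whole C–C skeleton, two rings and all relative stereochemistry arise in one step from a cheap acid without protecting groups. The sequence from A2 to the target could be about half as long as the chosen route, and this has to be conceded.
- Weak points: the radical coupling offers no handle for absolute control, so A2 is racemic and a resolution is needed, and other coupling modes of the radical compete. A2 holds both benzylic carbons as lactone C–O and both terminal carbons as carbonyls, whereas the target needs one benzylic CH2, one carbinol, one carbonyl and one CH2O. That means hydrogenolysing exactly one of two equivalent benzylic C–O bonds, reducing one lactone beside a free acid and relactonising.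
- Comparison: both plans must tell two like groups apart. The chosen plan sets against the brevity of A2 an absolute configuration fixed by an auxiliary and a differentiation that is driven by a thermodynamic bias instead of by stopping a reaction halfway.

**Alternative 2:** Both exocyclic C–C bonds of the lactone are cut at once, C4–C(benzylic) and C3–C(carbinol), leading to (5R)‑5‑menthyloxy‑2(5H)‑furanone A3, aryl dithiane A4 and silylated vanillin A5. Forward, lithiated A4 adds to C4 of A3 anti to the menthyloxy group; the enolate, exchanged to titanium with ClTi(Oi‑Pr)3, adds to A5 trans to the new C4 substituent and gives A6.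
- Merits: two C–C bonds and the C3/C4 relationship are made in one flask, relayed reliably from the acetal centre. C4 is set kinetically with strong precedent for this substrate class, which is better than resting it on an equilibrium, and the route is shorter and more convergent than the chosen one.
- Weak points: the carbinol configuration depends on which aldehyde face a lactone enolate attacks, a choice that is usually poorly controlled and that the metal exchange may or may not improve. Desulfurisation with Raney Ni then has to spare a benzylic C–O bond. Converting the acetal carbon into the ring CH2O requires hydrolysis and reduction of an aldehyde acid under basic conditions on a β‑hydroxy acid.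
- Comparison: the chosen plan sets against this a carbinol/C3 pair fixed in a closed transition state in 12, and no sulfur, Raney Ni or basic step after the carbinol exists.

**Alternative 3:** The C3–C(carbinol) bond is cut together with a bond from the carbinol oxygen to C2, which leads to a β‑lactone and back to (R)‑acid chloride A7 and vanillin acetate A8. Forward, dehydrohalogenation of A7 with i‑Pr2NEt and (2+2) cycloaddition with A8 under O‑trimethylsilylquinidine (or the quinine pseudoenantiomer) and LiClO4 gives cis‑β‑lactone A9. Removal of the primary silyl ether then lets the hydroxymethyl group expand the ring by acyl transfer and frees the carbinol.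
- Merits: the step is catalytic in the chiral controller and sets C3 and the carbinol together. The strain‑driven acyl transfer is irreversible and unveils the carbinol without a protecting group. C4 is fixed beforehand in A7, so nothing depends on an equilibrium; in this respect it is superior to the chosen plan.
- Weak points: electron‑rich aromatic aldehydes are poor partners in alkaloid‑catalysed ketene–aldehyde cycloadditions. A 4‑aryl β‑lactone with a para oxygen substituent ionises easily at the benzylic C–O bond (decarboxylation, epimerisation). The stereocentre in A7 creates matched and mismatched pairings with the catalyst. A7 needs its own asymmetric synthesis, so the total length is no shorter.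
- Comparison: the chosen plan sets against the better C4 control of A9 a boron aldol that is dependable for this aldehyde type and intermediates that are ordinary silyl ethers. It pays with a stoichiometric auxiliary.

Key step: step 9

## Route

Remark on the chemistry: an aryl TBS ether is not expected to outlast the alkaline hydroperoxide of step 8, so both phenols are carried as TIPS ethers; the carbinol carries TBS.

Step 1
Reactants: 1 diethyl allylmalonate
Product: 2 2‑allylpropane‑1,3‑diol
Conditions: LiAlH4, THF, 0 °C → reflux; H2O, aq. NaOH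
Reagents that add atoms: none
Why: LiAlH4 reduction of both malonate esters to the 1,3‑diol; the isolated terminal alkene is inert to hydride.

Step 2
Reactants: 2 2‑allylpropane‑1,3‑diol
Product: 3 5‑allyl‑2,2‑dimethyl‑1,3‑dioxane
Conditions: Me2C(OMe)2, TsOH·H2O (cat.), CH2Cl2, rt
Reagents that add atoms: 2,2‑dimethoxypropane, COC(C)(C)OC
Why: Acid‑catalysed transketalisation of a 1,3‑diol to its six‑membered acetonide, driven by release of methanol.

Step 3
Reactants: 3 5‑allyl‑2,2‑dimethyl‑1,3‑dioxane
Product: 4 2‑(2,2‑dimethyl‑1,3‑dioxan‑5‑yl)acetic acid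
Conditions: KMnO4 (5 mol %), NaIO4 (4 equiv), K2CO3, t‑BuOH/H2O, rt; citric acid to pH 4, 0 °C
Reagents that add atoms: sodium periodate, [Na+].[O-]I(=O)(=O)=O; water, O
Why: Lemieux–von Rudloff oxidation: catalytic permanganate, regenerated by periodate, cleaves the terminal alkene and takes the aldehyde on to the acid; the mildly basic medium and the cold, brief acidification keep the acetonide intact.

Step 4
Reactants: 4 2‑(2,2‑dimethyl‑1,3‑dioxan‑5‑yl)acetic acid; 5 (S)‑4‑benzyloxazolidin‑2‑one
Product: 7 (S)‑4‑benzyl‑3‑[2‑(2,2‑dimethyl‑1,3‑dioxan‑5‑yl)acetyl]oxazolidin‑2‑one, via mixed pivalic anhydride 6 (not isolated)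
Conditions: PivCl, Et3N, THF, −20 °C; then 5, LiCl, −20 °C → rt
Reagents that add atoms: none
Why: N‑Acylation of the oxazolidinone through a mixed pivalic anhydride with LiCl/Et3N activation; the nucleophile attacks the unhindered carbonyl of the anhydride and the non‑acidic conditions spare the acetonide.

Step 5
Reactants: 8 vanillin
Product: 9 3‑methoxy‑4‑(triisopropylsilyloxy)benzaldehyde
Conditions: TIPSCl, imidazole, DMF, rt
Reagents that add atoms: triisopropylsilyl chloride, CC(C)[Si](Cl)(C(C)C)C(C)C
Why: Imidazole‑mediated silylation of a phenol; TIPS is chosen for its resistance to the basic hydroperoxide of step 8.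

Step 6
Reactants: 7 (S)‑4‑benzyl‑3‑[2‑(2,2‑dimethyl‑1,3‑dioxan‑5‑yl)acetyl]oxazolidin‑2‑one; 9 3‑methoxy‑4‑(triisopropylsilyloxy)benzaldehyde
Product: 12 (S)‑4‑benzyl‑3‑[(2S,3S)‑2‑(2,2‑dimethyl‑1,3‑dioxan‑5‑yl)‑3‑hydroxy‑3‑(3‑methoxy‑4‑triisopropylsilyloxyphenyl)propanoyl]oxazolidin‑2‑one, via Z‑dibutylboron enolate 10 (not isolated), via dibutylboron aldolate 11 (not isolated)
Conditions: Bu2BOTf, i‑Pr2NEt, CH2Cl2, −78 → 0 °C; 9, −78 → 0 °C; pH 7 buffer, MeOH, 30% H2O2, 0 °C
Reagents that add atoms: none
Why: Evans syn aldol: the Z‑boron enolate reacts through a chair Zimmerman–Traxler transition state with the auxiliary carbonyl turned away from the enolate oxygen, and the aldehyde approaches the face opposite the benzyl group; this should give the (2S,3S) syn adduct, fixing the future C3 and the carbinol carbon in one step.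

Step 7
Reactants: 12 aldol adduct
Product: 13 (S)‑4‑benzyl‑3‑[(2S,3S)‑3‑(tert‑butyldimethylsilyloxy)‑2‑(2,2‑dimethyl‑1,3‑dioxan‑5‑yl)‑3‑(3‑methoxy‑4‑triisopropylsilyloxyphenyl)propanoyl]oxazolidin‑2‑one
Conditions: TBSOTf, 2,6‑lutidine, CH2Cl2, −78 → 0 °C
Reagents that add atoms: tert‑butyldimethylsilyl triflate, CC(C)(C)[Si](C)(C)OS(=O)(=O)C(F)(F)F
Why: Silyl triflate silylation of a hindered secondary alcohol under buffered conditions that leave the acetonide alone; the ether blocks retro‑aldol cleavage and benzylic ionisation and supplies the bulk on which step 9 relies.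

Step 8
Reactants: 13 silylated imide
Product: 15 (2S,3S)‑3‑(tert‑butyldimethylsilyloxy)‑2‑(2,2‑dimethyl‑1,3‑dioxan‑5‑yl)‑3‑(3‑methoxy‑4‑triisopropylsilyloxyphenyl)propanoic acid, via peroxy acid 14 (not isolated)
Conditions: LiOH·H2O, 30% H2O2, THF/H2O (3:1), 0 °C → rt; aq. Na2SO3; 1 M HCl to pH 4, 0 °C
Reagents that add atoms: hydrogen peroxide, OO
Why: Hydroperoxide hydrolysis of an N‑acyl oxazolidinone: the small, weakly basic hydroperoxide anion attacks the exocyclic carbonyl even of hindered imides, the peroxy acid is reduced by sulfite, and the α‑centre is not enolised; auxiliary 5 is recovered and the cold acidification to pH 4 spares the acetonide.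

Step 9
Reactants: 15 acetonide acid
Product: 18 trans‑(3S,4S)‑3‑[(S)‑(tert‑butyldimethylsilyloxy)(3‑methoxy‑4‑triisopropylsilyloxyphenyl)methyl]‑4‑(hydroxymethyl)dihydrofuran‑2(3H)‑one, via diol acid 16 (not isolated), via cis‑lactone 17 (not isolated)
Conditions: PPTS (0.2 equiv), MeOH, 40 °C; evaporate; CSA (0.1 equiv), CH2Cl2, rt, until the cis/trans ratio no longer changes
Reagents that add atoms: none
Why: PPTS in methanol transketalises the acetonide of 15 to diol acid 16, and either hydroxymethyl oxygen then attacks the carboxyl carbon in a 5‑exo‑trig acyl substitution that forms the C2–O1 bond and the γ‑lactone, giving 17 and 18. Under anhydrous CSA the free arm of each lactone adds, again 5‑exo‑trig, to the protonated lactone carbonyl; the resulting 2,6‑dioxabicyclo[2.2.1]heptan‑1‑ol tetrahedral intermediate can expel either ring oxygen, so 17 and 18 interconvert while no bond to C3 or to the carbinol carbon is broken. The closest known reaction type is the intramolecular transesterification by which β‑(hydroxymethyl)‑γ‑butyrolactones exchange their two arms, combined with the established preference of 3,4‑disubstituted butanolides for the trans arrangement. The only new stereocentre, C4, is thus set under thermodynamic control by C3, fixed in step 6: in 18 the hydroxymethyl group lies trans to the bulky silyloxy(aryl)methyl group, in 17 cis. The selectivity needed is that between the two diastereotopic arms; it is secured by the size of the C3 substituent (the reason the TBS ether is installed first) and by working under acid, where C3 is not enolised and the syn aldol relationship is safe. Both silyl ethers should survive, because the benzylic cation is disfavoured by the adjacent carbonyl‑bearing carbon and an aryl TIPS ether is inert to mild acid. The position of the equilibrium is the quantity to be verified; any 17 that remains can be separated and resubmitted.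

Step 10
Reactants: 18 trans hydroxymethyl lactone
Product: 19 trans‑(3S,4R)‑3‑[(S)‑(tert‑butyldimethylsilyloxy)(3‑methoxy‑4‑triisopropylsilyloxyphenyl)methyl]‑4‑(iodomethyl)dihydrofuran‑2(3H)‑one
Conditions: I2, PPh3, imidazole, CH2Cl2, 0 °C → rt
Reagents that add atoms: iodine, II
Why: Appel reaction: the primary alcohol is activated as an alkoxyphosphonium ion and displaced by iodide; once the free arm is gone the lactone can no longer exchange, so C4 is locked (the descriptor changes from S to R only through priority).

Step 11
Reactants: 20 4‑bromo‑2‑methoxyphenol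
Product: 21 (4‑bromo‑2‑methoxyphenoxy)triisopropylsilane
Conditions: TIPSCl, imidazole, DMF, rt
Reagents that add atoms: triisopropylsilyl chloride, CC(C)[Si](Cl)(C(C)C)C(C)C
Why: Imidazole‑mediated silylation of the phenol, so that no acidic O–H interferes with the reductive coupling.

Step 12
Reactants: 19 iodomethyl lactone; 21 (4‑bromo‑2‑methoxyphenoxy)triisopropylsilane
Product: 22 trans‑(3S,4R)‑3‑[(S)‑(tert‑butyldimethylsilyloxy)(3‑methoxy‑4‑triisopropylsilyloxyphenyl)methyl]‑4‑(3‑methoxy‑4‑triisopropylsilyloxybenzyl)dihydrofuran‑2(3H)‑one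
Conditions: NiI2·xH2O (10 mol %), 4,4'‑di‑tert‑butyl‑2,2'‑bipyridine (10 mol %), pyridine (10 mol %), NaI (25 mol %), Zn powder (2 equiv), DMPU, 60 °C
Reagents that add atoms: none
Why: Nickel‑catalysed reductive cross‑electrophile coupling: the aryl bromide adds oxidatively to zerovalent nickel, the arylnickel species captures the primary alkyl radical generated from the iodide, and reductive elimination forms the CH2–aryl bond with Zn as terminal reductant; the conditions are base‑free, tolerate lactones and silyl ethers, and touch no stereocentre.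

Step 13
Reactants: 22 tris‑silyl lactone
Product: 23 (3S,4R)‑3‑[(S)‑hydroxy(4‑hydroxy‑3‑methoxyphenyl)methyl]‑4‑(4‑hydroxy‑3‑methoxybenzyl)dihydrofuran‑2(3H)‑one
Conditions: Bu4NF (4 equiv), AcOH (4 equiv), THF, 0 °C → rt
Reagents that add atoms: none
Why: Fluoride‑mediated cleavage of the three Si–O bonds; acetic acid buffers the medium so that phenoxide and alkoxide concentrations stay low, which guards against retro‑aldol cleavage, C3 epimerisation and quinone methide formation.

## Compound list

1 | diethyl allylmalonate | CCOC(=O)C(CC=C)C(=O)OCC | starting material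
2 | 2‑allylpropane‑1,3‑diol | OCC(CC=C)CO | intermediate
3 | 5‑allyl‑2,2‑dimethyl‑1,3‑dioxane | C=CCC1COC(C)(C)OC1 | intermediate
4 | 2‑(2,2‑dimethyl‑1,3‑dioxan‑5‑yl)acetic acid | OC(=O)CC1COC(C)(C)OC1 | intermediate
5 | (S)‑4‑benzyloxazolidin‑2‑one | O=C1OC[C@H](Cc2ccccc2)N1 | starting material
6 | 2‑(2,2‑dimethyl‑1,3‑dioxan‑5‑yl)acetic pivalic anhydride (not isolated) | CC(C)(C)C(=O)OC(=O)CC1COC(C)(C)OC1 | intermediate
7 | (S)‑4‑benzyl‑3‑[2‑(2,2‑dimethyl‑1,3‑dioxan‑5‑yl)acetyl]oxazolidin‑2‑one | O=C1OC[C@H](Cc2ccccc2)N1C(=O)CC3COC(C)(C)OC3 | intermediate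
8 | vanillin | COc1cc(C=O)ccc1O | starting material
9 | 3‑methoxy‑4‑(triisopropylsilyloxy)benzaldehyde | COc1cc(C=O)ccc1O[Si](C(C)C)(C(C)C)C(C)C | intermediate
10 | Z‑dibutylboron enolate of 7 (not isolated) | O=C1OC[C@H](Cc2ccccc2)N1/C(OB(CCCC)CCCC)=C/C3COC(C)(C)OC3 | intermediate
11 | O‑dibutylboryl aldolate of 12 (not isolated) | O=C1OC[C@H](Cc2ccccc2)N1C(=O)[C@@H](C3COC(C)(C)OC3)[C@H](OB(CCCC)CCCC)c4ccc(O[Si](C(C)C)(C(C)C)C(C)C)c(OC)c4 | intermediate
12 | (S)‑4‑benzyl‑3‑[(2S,3S)‑2‑(2,2‑dimethyl‑1,3‑dioxan‑5‑yl)‑3‑hydroxy‑3‑(3‑methoxy‑4‑triisopropylsilyloxyphenyl)propanoyl]oxazolidin‑2‑one | O=C1OC[C@H](Cc2ccccc2)N1C(=O)[C@@H](C3COC(C)(C)OC3)[C@H](O)c4ccc(O[Si](C(C)C)(C(C)C)C(C)C)c(OC)c4 | intermediate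
13 | 3‑O‑TBS ether of 12 | O=C1OC[C@H](Cc2ccccc2)N1C(=O)[C@@H](C3COC(C)(C)OC3)[C@H](O[Si](C)(C)C(C)(C)C)c4ccc(O[Si](C(C)C)(C(C)C)C(C)C)c(OC)c4 | intermediate
14 | (2S,3S)‑3‑(TBS‑oxy)‑2‑(2,2‑dimethyl‑1,3‑dioxan‑5‑yl)‑3‑(3‑methoxy‑4‑TIPS‑oxyphenyl)propaneperoxoic acid (not isolated) | CC1(C)OCC(CO1)[C@H](C(=O)OO)[C@H](O[Si](C)(C)C(C)(C)C)c1ccc(O[Si](C(C)C)(C(C)C)C(C)C)c(OC)c1 | intermediate
15 | (2S,3S)‑3‑(TBS‑oxy)‑2‑(2,2‑dimethyl‑1,3‑dioxan‑5‑yl)‑3‑(3‑methoxy‑4‑TIPS‑oxyphenyl)propanoic acid | CC1(C)OCC(CO1)[C@H](C(=O)O)[C@H](O[Si](C)(C)C(C)(C)C)c1ccc(O[Si](C(C)C)(C(C)C)C(C)C)c(OC)c1 | intermediate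
16 | (2S,3S)‑3‑(TBS‑oxy)‑2‑(1,3‑dihydroxypropan‑2‑yl)‑3‑(3‑methoxy‑4‑TIPS‑oxyphenyl)propanoic acid (not isolated) | OCC(CO)[C@H](C(=O)O)[C@H](O[Si](C)(C)C(C)(C)C)c1ccc(O[Si](C(C)C)(C(C)C)C(C)C)c(OC)c1 | intermediate
17 | cis‑(3S,4R)‑3‑[(S)‑(TBS‑oxy)(3‑methoxy‑4‑TIPS‑oxyphenyl)methyl]‑4‑(hydroxymethyl)dihydrofuran‑2(3H)‑one (not isolated) | O=C1OC[C@@H](CO)[C@H]1[C@H](O[Si](C)(C)C(C)(C)C)c1ccc(O[Si](C(C)C)(C(C)C)C(C)C)c(OC)c1 | intermediate
18 | trans‑(3S,4S)‑3‑[(S)‑(TBS‑oxy)(3‑methoxy‑4‑TIPS‑oxyphenyl)methyl]‑4‑(hydroxymethyl)dihydrofuran‑2(3H)‑one | O=C1OC[C@H](CO)[C@H]1[C@H](O[Si](C)(C)C(C)(C)C)c1ccc(O[Si](C(C)C)(C(C)C)C(C)C)c(OC)c1 | intermediate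
19 | trans‑(3S,4R)‑3‑[(S)‑(TBS‑oxy)(3‑methoxy‑4‑TIPS‑oxyphenyl)methyl]‑4‑(iodomethyl)dihydrofuran‑2(3H)‑one | O=C1OC[C@H](CI)[C@H]1[C@H](O[Si](C)(C)C(C)(C)C)c1ccc(O[Si](C(C)C)(C(C)C)C(C)C)c(OC)c1 | intermediate
20 | 4‑bromo‑2‑methoxyphenol | COc1cc(Br)ccc1O | starting material
21 | (4‑bromo‑2‑methoxyphenoxy)triisopropylsilane | COc1cc(Br)ccc1O[Si](C(C)C)(C(C)C)C(C)C | intermediate
22 | trans‑(3S,4R)‑3‑[(S)‑(TBS‑oxy)(3‑methoxy‑4‑TIPS‑oxyphenyl)methyl]‑4‑(3‑methoxy‑4‑TIPS‑oxybenzyl)dihydrofuran‑2(3H)‑one | COc1cc(C[C@H]2COC(=O)[C@@H]2[C@H](O[Si](C)(C)C(C)(C)C)c2ccc(O[Si](C(C)C)(C(C)C)C(C)C)c(OC)c2)ccc1O[Si](C(C)C)(C(C)C)C(C)C | intermediate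
23 | (3S,4R)‑3‑[(S)‑hydroxy(4‑hydroxy‑3‑methoxyphenyl)methyl]‑4‑(4‑hydroxy‑3‑methoxybenzyl)dihydrofuran‑2(3H)‑one | COc1cc(C[C@H]2COC(=O)[C@@H]2[C@H](O)c2ccc(O)c(OC)c2)ccc1O | target

## Step count and risks

Total: 13 steps. Longest linear sequence: 11 steps (steps 1–4, 6–10, 12 and 13, from 1 to 23).

**Step 9 (key step).** The acyl transfer may be slow under acid mild enough for the silyl ethers, or the trans preference may be smaller than hoped; stronger acid would invite benzylic ionisation and loss of the TBS ether. The fallback sets out from 15 and returns at 18. Only the PPTS stage is run, giving the unequilibrated mixture of 17 and 18. This mixture is oxidised with Dess–Martin periodinane (NaHCO3, CH2Cl2) to the cis‑4‑formyl lactone F1 and the trans‑4‑formyl lactone F2. C4 is now α to an aldehyde, so catalytic Et3N in CH2Cl2 should drain F1 into the more stable F2 by enolisation. NaBH4 in THF/MeOH at −40 °C then reduces F2 to 18. The selection principle changes from acyl transfer to C–H epimerisation, at the cost of two extra steps.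

**Step 8.** Attack at the crowded exocyclic carbonyl may be slow, so that endocyclic opening of the oxazolidinone ring competes and long exposure starts to erode the aryl silyl ether. The fallback sets out from 13 and returns at 15. The auxiliary is removed reductively (LiBH4, MeOH, THF, 0 °C) to give the primary alcohol F3 with recovery of 5. Dess–Martin oxidation gives the aldehyde F4, and Pinnick oxidation (NaClO2, NaH2PO4, 2‑methyl‑2‑butene, t‑BuOH/H2O) gives 15.

**Step 12.** Oxidative addition of the electron‑rich aryl bromide may lag behind activation of the alkyl iodide, which is then consumed by homocoupling or reduction. The fallback sets out from 19 and returns at 22. Zn is inserted into the C–I bond (Zn dust, LiCl, THF, rt) to give the alkylzinc iodide F5. F5 is then joined to 21 by Negishi coupling (Pd(OAc)2, SPhos, THF, rt → 50 °C).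

**Step 13.** The hindered secondary silyl ether may need long exposure to fluoride, during which phenoxide formation opens the way to retro‑aldol cleavage, C3 epimerisation or quinone methide formation. The fallback sets out from 22 and returns at 23. The secondary TBS ether is removed first under acidic fluoride (aqueous HF, MeCN, 0 °C), which aryl TIPS ethers resist, to give the bis(aryl TIPS) carbinol F6. The two aryl TIPS ethers are then cleaved within minutes by Bu4NF/AcOH in THF at −20 °C.

## Further compounds

F1 | step 9 | cis‑(3S,4S)‑4‑formyl‑3‑[(S)‑(TBS‑oxy)(3‑methoxy‑4‑TIPS‑oxyphenyl)methyl]dihydrofuran‑2(3H)‑one | O=C1OC[C@@H](C=O)[C@H]1[C@H](O[Si](C)(C)C(C)(C)C)c1ccc(O[Si](C(C)C)(C(C)C)C(C)C)c(OC)c1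
F2 | step 9 | trans‑(3S,4R)‑4‑formyl‑3‑[(S)‑(TBS‑oxy)(3‑methoxy‑4‑TIPS‑oxyphenyl)methyl]dihydrofuran‑2(3H)‑one | O=C1OC[C@H](C=O)[C@H]1[C@H](O[Si](C)(C)C(C)(C)C)c1ccc(O[Si](C(C)C)(C(C)C)C(C)C)c(OC)c1
F3 | step 8 | (2R,3S)‑3‑(TBS‑oxy)‑2‑(2,2‑dimethyl‑1,3‑dioxan‑5‑yl)‑3‑(3‑methoxy‑4‑TIPS‑oxyphenyl)propan‑1‑ol | CC1(C)OCC(CO1)[C@H](CO)[C@H](O[Si](C)(C)C(C)(C)C)c1ccc(O[Si](C(C)C)(C(C)C)C(C)C)c(OC)c1
F4 | step 8 | (2S,3S)‑3‑(TBS‑oxy)‑2‑(2,2‑dimethyl‑1,3‑dioxan‑5‑yl)‑3‑(3‑methoxy‑4‑TIPS‑oxyphenyl)propanal | CC1(C)OCC(CO1)[C@H](C=O)[C@H](O[Si](C)(C)C(C)(C)C)c1ccc(O[Si](C(C)C)(C(C)C)C(C)C)c(OC)c1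
F5 | step 12 | trans‑(3S,4R)‑3‑[(S)‑(TBS‑oxy)(3‑methoxy‑4‑TIPS‑oxyphenyl)methyl]‑4‑[(iodozincio)methyl]dihydrofuran‑2(3H)‑one | O=C1OC[C@H](C[Zn]I)[C@H]1[C@H](O[Si](C)(C)C(C)(C)C)c1ccc(O[Si](C(C)C)(C(C)C)C(C)C)c(OC)c1
F6 | step 13 | trans‑(3S,4R)‑3‑[(S)‑hydroxy(3‑methoxy‑4‑TIPS‑oxyphenyl)methyl]‑4‑(3‑methoxy‑4‑TIPS‑oxybenzyl)dihydrofuran‑2(3H)‑one | COc1cc(C[C@H]2COC(=O)[C@@H]2[C@H](O)c2ccc(O[Si](C(C)C)(C(C)C)C(C)C)c(OC)c2)ccc1O[Si](C(C)C)(C(C)C)C(C)C
A1 | alternative 1 | (E)‑ferulic acid | COc1cc(/C=C/C(=O)O)ccc1O
A2 | alternative 1 | cis‑fused 2,6‑bis(4‑hydroxy‑3‑methoxyphenyl)‑3,7‑dioxabicyclo[3.3.0]octane‑4,8‑dione with exo aryl groups (formed as racemate; needed enantiomer drawn) | O=C1O[C@H](c2ccc(O)c(OC)c2)[C@H]2C(=O)O[C@H](c3ccc(O)c(OC)c3)[C@@H]12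
A3 | alternative 2 | (5R)‑5‑(l‑menthyloxy)furan‑2(5H)‑one | O=C1C=C[C@H](O[C@@H]2C[C@H](C)CC[C@H]2C(C)C)O1
A4 | alternative 2 | 2‑[4‑(TBS‑oxy)‑3‑methoxyphenyl]‑1,3‑dithiane | COc1cc(C2SCCCS2)ccc1O[Si](C)(C)C(C)(C)C
A5 | alternative 2 | 4‑(TBS‑oxy)‑3‑methoxybenzaldehyde | COc1cc(C=O)ccc1O[Si](C)(C)C(C)(C)C
A6 | alternative 2 | trans,trans 5‑menthyloxy lactone with the aryl dithianyl group at C4 and the (S)‑hydroxy(aryl)methyl group at C3 | O=C1O[C@@H](O[C@@H]2C[C@H](C)CC[C@H]2C(C)C)[C@H](C2(c3ccc(O[Si](C)(C)C(C)(C)C)c(OC)c3)SCCCS2)[C@H]1[C@H](O)c1ccc(O[Si](C)(C)C(C)(C)C)c(OC)c1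
A7 | alternative 3 | (R)‑4‑(TBS‑oxy)‑3‑[4‑(TBS‑oxy)‑3‑methoxybenzyl]butanoyl chloride | ClC(=O)C[C@H](CO[Si](C)(C)C(C)(C)C)Cc1ccc(O[Si](C)(C)C(C)(C)C)c(OC)c1
A8 | alternative 3 | vanillin acetate | CC(=O)Oc1ccc(C=O)cc1OC
A9 | alternative 3 | (3S,4S)‑cis‑4‑(4‑acetoxy‑3‑methoxyphenyl)‑3‑[(R)‑1‑(TBS‑oxy)‑3‑(4‑TBS‑oxy‑3‑methoxyphenyl)propan‑2‑yl]oxetan‑2‑one | O=C1O[C@H](c2ccc(OC(C)=O)c(OC)c2)[C@@H]1[C@H](CO[Si](C)(C)C(C)(C)C)Cc1ccc(O[Si](C)(C)C(C)(C)C)c(OC)c1
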